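The plan hinges on hidden symmetry at C2. Apart from methyl and oxygen, this quaternary carbon holds the C3–C4 ethylene bridge of the pyran ring and the C1'=C2' alkene of the side chain, one ethyl-type and one vinyl-type branch of equal length. Both can be vinyl groups in an achiral precursor, a 2-bromoaryl ether of methyl divinyl carbinol (tert-butyl 3-bromo-4-[(3-methylpenta-1,4-dien-3-yl)oxy]benzoate). One operation then lets a chiral copper hydride metalate the terminus (C4) of a single enantiotopic vinyl group and lets palladium bond C4 to C4a. This creates the C4–C4a bond, the pyran ring and the (R) centre together. A Heck reaction extends the surviving vinyl group.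

Key step: step 2

Remarks before the steps
- Configuration: at C2 the ranking is O1 > C1' > C3 > CH3. The target SMILES corresponds to (R), and the same descriptor holds for every chiral intermediate below.
- Spectator group: the carboxyl group travels as a tert-butyl ester. A potassium tert-alkoxide would transesterify a methyl ester quickly, and the methoxide released would itself displace fluoride.
- Ligand: which antipode of DTBM-SEGPHOS leads to (R) cannot be predicted. Both are equally available, and the one that delivers the (R)-chroman, as shown by correlation, is taken.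

Step 1
Reactants: 1 tert-butyl 3-bromo-4-fluorobenzoate; 2 3-methylpenta-1,4-dien-3-ol
Product: 4 tert-butyl 3-bromo-4-[(3-methylpenta-1,4-dien-3-yl)oxy]benzoate (achiral), via potassium alkoxide 3 (not isolated)
Conditions: 2 (1.2 equiv), KHMDS (1.15 equiv), THF, 0 °C; then 1, DMF, 0 °C → rt
Reagents that add atoms: none
Why: Nucleophilic aromatic substitution by addition–elimination: the para ester and the ortho bromine activate C4, fluoride leaves far faster than bromide, the tert-butyl ester resists acyl attack by the hindered alkoxide, a slight deficit of KHMDS leaves no amide base that could metalate the ring, and staying at or below room temperature keeps the bis-allylic aryl ether from aromatic Claisen rearrangement.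

Step 2
Reactants: 4 tert-butyl 3-bromo-4-[(3-methylpenta-1,4-dien-3-yl)oxy]benzoate
Product: 6 tert-butyl (R)-2-methyl-2-vinylchroman-6-carboxylate, via pinacol boronate 5 (not isolated)
Conditions: (i) CuCl (5 mol %), DTBM-SEGPHOS (5.5 mol %; ligand antipode chosen to give 6), KOt-Bu (10 mol %), HBpin (1.0 equiv, slow addition), toluene, 0 °C → rt; (ii) same flask, RuPhos Pd G3 (5 mol %), 2 M aq K3PO4 (3 equiv), THF, 60 °C, stopped at full conversion
Reagents that add atoms: none
Why: Proposed new method: the ligated copper hydride formed from CuCl, KOt-Bu and HBpin adds across one vinyl group with H to C3 and Cu to C4, σ-bond metathesis with HBpin passes C4 from copper to boron and returns the hydride, and once Pd and base are added Pd(0) inserts into C4a–Br, the boronate hands C4 to palladium and reductive elimination makes C4–C4a. Boron is interposed on purpose, because hydrocupration is irreversible and both metals are present only in a few mol %, so a direct copper-to-palladium handover would mostly pair an alkylcopper with the arylpalladium unit of a different molecule and give oligomers, whereas the boronate equips every molecule with its own nucleophile. The closest known reaction types are CuH-catalysed anti-Markovnikov hydroboration and CuH/Pd hydroarylation of terminal alkenes, copper-catalysed desymmetrisation of prochiral dienes and the intramolecular B-alkyl Suzuki–Miyaura coupling, and what has not been shown is selection between the two vinyl groups of a tertiary divinylcarbinyl aryl ether. In ring-closure terms the outcome is a 6-endo hydroarylation, reached by C–C reductive elimination from a seven-membered oxapalladacycle and not by alkene insertion, whose preference would be 5-exo. C2 becomes stereogenic at the hydrocupration, so its configuration is controlled only by the bisphosphine on copper, and any second hydroboration consumes mainly the minor enantiomer, which still carries the faster-reacting vinyl group. The step needs Cu at C4 and not C3 (the fully substituted C2 shields C3, which also avoids a β-aryloxy copper species), a single addition (1.0 equiv of HBpin), and boron-to-palladium transfer ahead of 5-exo insertion of the remaining vinyl group or Pd(0) ionisation of the allylic C2–O bond (palladium enters only after the bis-allylic ether is consumed, and the electron-poor C4a–Br bond captures Pd(0) quickly).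

Step 3
Reactants: 7 dihydro-β-ionone
Product: 9 2-(but-3-yn-1-yl)-1,3,3-trimethylcyclohex-1-ene, via enol phosphate 8 (not isolated)
Conditions: LDA (1.05 equiv), THF, −78 °C; ClP(O)(OEt)2, −78 °C → rt; LDA (2.3 equiv), −78 °C → rt; H2O
Reagents that add atoms: none
Why: Methyl ketone to terminal alkyne by way of the enol phosphate: kinetic deprotonation at the methyl group, O-phosphorylation and LDA-induced elimination of diethyl phosphate give the acetylide, which water protonates, while the tetrasubstituted ring alkene is inert to these reagents.

Step 4
Reactants: 9 2-(but-3-yn-1-yl)-1,3,3-trimethylcyclohex-1-ene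
Product: 11 2-[(3E)-4-iodo-3-methylbut-3-en-1-yl]-1,3,3-trimethylcyclohex-1-ene, via alkenylalane 10 (not isolated)
Conditions: Me3Al (2 equiv), Cp2ZrCl2 (0.25 equiv), CH2Cl2, 0 °C → rt; then I2, THF, −30 → 0 °C
Reagents that add atoms: trimethylaluminium C[Al](C)C; iodine II
Why: Zirconium-catalysed Negishi carboalumination adds methyl and aluminium syn across the alkyne with aluminium on the terminal carbon, and iodinolysis of the C–Al bond with retention fixes the E geometry that becomes C3'=C4' of the target.

Step 5
Reactants: 6 tert-butyl (R)-2-methyl-2-vinylchroman-6-carboxylate; 11 2-[(3E)-4-iodo-3-methylbut-3-en-1-yl]-1,3,3-trimethylcyclohex-1-ene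
Product: 12 tert-butyl (R)-2-methyl-2-[(1E,3E)-4-methyl-6-(2,6,6-trimethylcyclohex-1-en-1-yl)hexa-1,3-dien-1-yl]chroman-6-carboxylate
Conditions: 11 (1.3 equiv), Pd(OAc)2 (10 mol %), Ag2CO3 (1.2 equiv), DMF, rt → 45 °C, dark
Reagents that add atoms: none
Why: Mizoroki–Heck alkenylation under ligand-free silver carbonate conditions: the alkenylpalladium iodide, formed with retention of the E geometry, adds to the vinyl group with carbon going to the unhindered terminus C2', and syn β-hydride elimination, possible only from C2' because C2 bears no hydrogen, gives the E C1'=C2' alkene, while silver removes iodide and suppresses Pd–H re-addition, the excess of 11 keeps Pd(0) from ionising the allylic C2–O bond, and the stereocentre is not touched.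

Step 6
Reactants: 12 tert-butyl (R)-2-methyl-2-[(1E,3E)-4-methyl-6-(2,6,6-trimethylcyclohex-1-en-1-yl)hexa-1,3-dien-1-yl]chroman-6-carboxylate
Product: 14 (R)-2-methyl-2-[(1E,3E)-4-methyl-6-(2,6,6-trimethylcyclohex-1-en-1-yl)hexa-1,3-dien-1-yl]chroman-6-carboxylic acid (target), via potassium carboxylate 13 (not isolated)
Conditions: powdered KOH (10 equiv), THF, rt; then 10 % aq citric acid, 0 °C, to pH 4–5
Reagents that add atoms: potassium hydroxide [K+].[OH-]
Why: Saponification by acyl–oxygen cleavage: finely powdered KOH in THF supplies poorly solvated hydroxide that cleaves tert-butyl benzoates at ambient temperature, and the basic medium followed by a cold, mildly acidic work-up spares the acid-labile tertiary dienylic aryl ether, both E alkenes and the non-epimerisable C2.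

Compound list
1 | tert-butyl 3-bromo-4-fluorobenzoate | CC(C)(C)OC(=O)c1ccc(F)c(Br)c1 | starting material
2 | 3-methylpenta-1,4-dien-3-ol | C=CC(C)(O)C=C | starting material
3 | potassium 3-methylpenta-1,4-dien-3-olate | C=CC(C)([O-])C=C.[K+] | intermediate
4 | tert-butyl 3-bromo-4-[(3-methylpenta-1,4-dien-3-yl)oxy]benzoate | C=CC(C)(C=C)Oc1ccc(C(=O)OC(C)(C)C)cc1Br | intermediate
5 | tert-butyl 3-bromo-4-{[(3R)-3-methyl-5-(4,4,5,5-tetramethyl-1,3,2-dioxaborolan-2-yl)pent-1-en-3-yl]oxy}benzoate | C=C[C@@](C)(CCB1OC(C)(C)C(C)(C)O1)Oc1ccc(C(=O)OC(C)(C)C)cc1Br | intermediate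
6 | tert-butyl (R)-2-methyl-2-vinylchroman-6-carboxylate | C=C[C@@]1(C)CCc2cc(C(=O)OC(C)(C)C)ccc2O1 | intermediate
7 | dihydro-β-ionone, 4-(2,6,6-trimethylcyclohex-1-en-1-yl)butan-2-one | CC(=O)CCC1=C(C)CCCC1(C)C | starting material
8 | diethyl 4-(2,6,6-trimethylcyclohex-1-en-1-yl)but-1-en-2-yl phosphate | C=C(CCC1=C(C)CCCC1(C)C)OP(=O)(OCC)OCC | intermediate
9 | 2-(but-3-yn-1-yl)-1,3,3-trimethylcyclohex-1-ene | C#CCCC1=C(C)CCCC1(C)C | intermediate
10 | dimethyl[(1E)-2-methyl-4-(2,6,6-trimethylcyclohex-1-en-1-yl)but-1-en-1-yl]alane | C[Al](C)/C=C(\C)CCC1=C(C)CCCC1(C)C | intermediate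
11 | 2-[(3E)-4-iodo-3-methylbut-3-en-1-yl]-1,3,3-trimethylcyclohex-1-ene | I/C=C(\C)CCC1=C(C)CCCC1(C)C | intermediate
12 | tert-butyl (R)-2-methyl-2-[(1E,3E)-4-methyl-6-(2,6,6-trimethylcyclohex-1-en-1-yl)hexa-1,3-dien-1-yl]chroman-6-carboxylate | CC1=C(CC/C(C)=C/C=C/[C@@]2(C)CCc3cc(C(=O)OC(C)(C)C)ccc3O2)C(C)(C)CCC1 | intermediate
13 | potassium (R)-2-methyl-2-[(1E,3E)-4-methyl-6-(2,6,6-trimethylcyclohex-1-en-1-yl)hexa-1,3-dien-1-yl]chroman-6-carboxylate | CC1=C(CC/C(C)=C/C=C/[C@@]2(C)CCc3cc(C(=O)[O-])ccc3O2)C(C)(C)CCC1.[K+] | intermediate
14 | (R)-2-methyl-2-[(1E,3E)-4-methyl-6-(2,6,6-trimethylcyclohex-1-en-1-yl)hexa-1,3-dien-1-yl]chroman-6-carboxylic acid | CC1=C(CC/C(C)=C/C=C/[C@@]2(C)CCc3cc(C(=O)O)ccc3O2)C(C)(C)CCC1 | target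

Total step count: 6
Longest linear sequence: 4 steps (1, 2, 5, 6; the branch 3, 4, 5, 6 is equally long)

Steps most likely to fail

1. Step 2.
- What may go wrong:
  - weak discrimination between the two vinyl groups;
  - double hydroboration;
  - hydride delivery to the alkene terminus followed by expulsion of the aryloxide;
  - insertion of the arylpalladium unit into the neighbouring vinyl group before boron-to-palladium transfer;
  - reversible Pd(0) opening of the allylic C2–O bond, which erodes the enantiomeric purity.
- Fallback with known chemistry, from 4 back to 6: stoichiometric hydroboration of 4 with 9-BBN-H (1.0 equiv, THF, 0 °C → rt) gives the racemic B-alkyl-9-BBN adduct F1. Its much faster transmetalation allows an intramolecular B-alkyl Suzuki–Miyaura closure at room temperature (PdCl2(dppf), aq NaOH, THF) to the racemic vinylchroman F2. Preparative chromatography on a chiral stationary phase then delivers 6.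

2. Step 5.
- What may go wrong:
  - sluggish insertion at the neopentyl-like vinyl group;
  - loss of the aryloxide from the σ-alkylpalladium intermediate (Pd on C1' stands β to O1), with opening of the pyran ring;
  - scrambling of the diene geometry by Pd–H.
- Fallback, from 6 back to 12: Lemieux–Johnson cleavage (OsO4 cat., NaIO4, 2,6-lutidine, dioxane/H2O) gives the non-enolisable formylchroman F3. Takai olefination (CrCl2, CHI3, THF, 0 °C → rt) gives the (E)-iodovinylchroman F4. Negishi coupling of F4 gives 12 with both alkene geometries set before the C–C bond is made. Its partner is the alkenylalane 10, made from 9 as in step 4 without the iodine quench and freed of excess Me3Al in vacuo, and the coupling uses Pd(PPh3)4 and ZnCl2 (cat.) in THF at rt.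

3. Step 1.
- What may go wrong: displacement of fluoride is too slow at the temperatures the bis-allylic ether tolerates, so aromatic Claisen rearrangement or base-induced decay overtakes ether formation.
- Fallback, from 2 (through its alkoxide 3) back to 4: the alkoxide 3 is combined at −20 → 0 °C in THF/DMF with purchased 3-bromo-4-fluorobenzaldehyde. The formyl group activates the ring far more strongly than an ester and gives the aldehyde ether F5. Pinnick oxidation (NaClO2, NaH2PO4, 2-methyl-2-butene, t-BuOH/H2O) gives the acid F6. Boc2O, DMAP and t-BuOH at rt then install the tert-butyl ester of 4.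

Further compounds
F1 | step 2 | tert-butyl 4-{[5-(9-borabicyclo[3.3.1]nonan-9-yl)-3-methylpent-1-en-3-yl]oxy}-3-bromobenzoate (racemic) | C=CC(C)(CCB1C2CCCC1CCC2)Oc1ccc(C(=O)OC(C)(C)C)cc1Br
F2 | step 2 | tert-butyl 2-methyl-2-vinylchroman-6-carboxylate (racemic) | C=CC1(C)CCc2cc(C(=O)OC(C)(C)C)ccc2O1
F3 | step 5 | tert-butyl (R)-2-formyl-2-methylchroman-6-carboxylate | O=C[C@@]1(C)CCc2cc(C(=O)OC(C)(C)C)ccc2O1
F4 | step 5 | tert-butyl (R)-2-[(E)-2-iodovinyl]-2-methylchroman-6-carboxylate | I/C=C/[C@@]1(C)CCc2cc(C(=O)OC(C)(C)C)ccc2O1
F5 | step 1 | 3-bromo-4-[(3-methylpenta-1,4-dien-3-yl)oxy]benzaldehyde | C=CC(C)(C=C)Oc1ccc(C=O)cc1Br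
F6 | step 1 | 3-bromo-4-[(3-methylpenta-1,4-dien-3-yl)oxy]benzoic acid | C=CC(C)(C=C)Oc1ccc(C(=O)O)cc1Br
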